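Retrosynthesis: the C2–C3 and C4–C4a bonds of ring C are cut together. This removes a two-carbon C3–C4 unit (a terminal ynamide, with C4 masked as an enamide) and leaves an open O-aryl acylal in which O1–C2 already joins rings A and B.
The O1–C2 bond is then cut to a ring A phenol and a ring B aldehyde; each prenyl group is cut to an aryllithium and prenyl bromide; the C8 methyl is traced back to the formyl group of 2,4,6-trihydroxybenzaldehyde.
Forward: ring A phenol (steps 1–5), ring B aldehyde (steps 6–7), union at O1–C2 (step 8), ring C closed last by the annulation (step 9), then removal of the two MOM groups (step 10).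
Enabling feature: C4a is the only unsubstituted carbon of the phloroglucinol-type ring A and lies ortho to O1, and the 4'-methoxy group of ring B is para to C2. An O1=C2 oxocarbenium ion therefore forms easily and has a strongly nucleophilic arene carbon placed to close a six-membered ring once two carbons are inserted.
Stereochemistry: the single stereocentre C2 is set in step 9 by the chiral counter-anion of a Brønsted acid catalyst; the one later step is acidic, to avoid base-induced opening of the flavanone to the chalcone.

Key step: step 9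

Assumption: the sense of induction of the chiral acid in step 9 cannot be predicted with confidence; the enantiomer that favours the (2S) series, as judged from the first run, is the one to be used.

Step 1
Reactants: 1 2,4,6-trihydroxybenzaldehyde
Product: 2 2-hydroxy-4,6-bis(methoxymethoxy)benzaldehyde
Conditions: MOMCl (2.1 equiv), i-Pr2NEt, CH2Cl2, 0 °C to rt
Reagents that add atoms: chloromethyl methyl ether, COCCl
Why: O-alkylation of the para hydroxyl and of one ortho hydroxyl; the remaining ortho hydroxyl is hydrogen-bonded to the formyl group and stays free, which singles out the oxygen that becomes O1.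

Step 2
Reactants: 2 2-hydroxy-4,6-bis(methoxymethoxy)benzaldehyde
Product: 4 3,5-bis(methoxymethoxy)-2-methylphenol, via ethyl aryl carbonate 3 (not isolated)
Conditions: ClCO2Et, Et3N, THF, 0 °C; then NaBH4, THF/H2O, 0 °C to rt
Reagents that add atoms: none
Why: Reductive deoxygenation of an ortho-formyl phenol through its carbonate: borohydride reduces the aldehyde, the carbonate migrates to the benzylic oxygen and is eliminated to an ortho-quinone methide, which takes up a second hydride to give the methyl group; MOM ethers are stable to these basic conditions.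

Step 3
Reactants: 4 3,5-bis(methoxymethoxy)-2-methylphenol
Product: 5 [3,5-bis(methoxymethoxy)-2-methylphenoxy]triisopropylsilane
Conditions: TIPSCl, imidazole, DMF, rt
Reagents that add atoms: chlorotriisopropylsilane, CC(C)[Si](Cl)(C(C)C)C(C)C
Why: Standard silylation of a phenol; the bulky, non-coordinating silyl ether masks the acidic proton and steers the lithiation of step 4 away from the neighbouring ring position.

Step 4
Reactants: 5 [3,5-bis(methoxymethoxy)-2-methylphenoxy]triisopropylsilane
Product: 7 [3,5-bis(methoxymethoxy)-2-methyl-4-(3-methylbut-2-en-1-yl)phenoxy]triisopropylsilane, via aryllithium 6 (not isolated)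
Conditions: n-BuLi, THF, 0 °C; then CuBr·SMe2 (10 mol %), prenyl bromide, −78 °C to rt
Reagents that add atoms: 1-bromo-3-methylbut-2-ene (prenyl bromide), CC(C)=CCBr
Why: Directed ortho-metalation at the only ring C–H flanked by two MOM-oxy groups, followed by copper-catalysed SN2 allylation, should place the linear prenyl group on the carbon that becomes C6.

Step 5
Reactants: 7 [3,5-bis(methoxymethoxy)-2-methyl-4-(3-methylbut-2-en-1-yl)phenoxy]triisopropylsilane
Product: 8 3,5-bis(methoxymethoxy)-2-methyl-4-(3-methylbut-2-en-1-yl)phenol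
Conditions: TBAF, THF, 0 °C; aqueous work-up
Reagents that add atoms: none
Why: Fluoride cleavage of the aryl silyl ether frees the one hydroxyl that becomes O1; MOM ethers and the prenyl group are inert to fluoride.

Step 6
Reactants: 9 3-bromo-4-methoxybenzaldehyde
Product: 10 2-bromo-4-(dimethoxymethyl)-1-methoxybenzene
Conditions: HC(OMe)3, p-TsOH·H2O (cat.), MeOH, rt
Reagents that add atoms: trimethyl orthoformate, COC(OC)OC
Why: Acid-catalysed acetalisation protects the aldehyde against the organolithium chemistry of step 7.

Step 7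
Reactants: 10 2-bromo-4-(dimethoxymethyl)-1-methoxybenzene
Product: 13 4-methoxy-3-(3-methylbut-2-en-1-yl)benzaldehyde, via aryllithium 11 (not isolated), via prenylated dimethyl acetal 12 (not isolated)
Conditions: n-BuLi, THF, −78 °C; CuBr·SMe2 (10 mol %), prenyl bromide, −78 to 0 °C; then 1 M aq HCl, THF, rt
Reagents that add atoms: 1-bromo-3-methylbut-2-ene (prenyl bromide), CC(C)=CCBr; water, O
Why: Bromine–lithium exchange, copper-catalysed SN2 allylation with prenyl bromide and hydrolysis of the dimethyl acetal in the work-up should give the ring B aldehyde with the linear prenyl group.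

Step 8
Reactants: 13 4-methoxy-3-(3-methylbut-2-en-1-yl)benzaldehyde; 8 3,5-bis(methoxymethoxy)-2-methyl-4-(3-methylbut-2-en-1-yl)phenol
Product: 15 [3,5-bis(methoxymethoxy)-2-methyl-4-(3-methylbut-2-en-1-yl)phenoxy][4-methoxy-3-(3-methylbut-2-en-1-yl)phenyl]methyl pivalate (racemic), via chloro pivalate 14 (not isolated)
Conditions: 13, PivCl, ZnCl2 (2 mol %), CH2Cl2, −10 °C to rt; then 8, Cs2CO3, MeCN, 0 °C to rt
Reagents that add atoms: pivaloyl chloride, CC(C)(C)C(=O)Cl
Why: Lewis-acid-catalysed addition of an acyl chloride to an aldehyde gives a 1-chloroalkyl ester, which alkylates the phenoxide at oxygen (the chemistry of acyloxyalkyl aryl ethers) and so forms O1–C2; the hindered pivaloyl group resists acyl transfer, and the racemic acetal carbon is of no consequence because it becomes planar in step 9.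

Step 9
Reactants: 15 [3,5-bis(methoxymethoxy)-2-methyl-4-(3-methylbut-2-en-1-yl)phenoxy][4-methoxy-3-(3-methylbut-2-en-1-yl)phenyl]methyl pivalate; 16 N-ethynyl-N,4-dimethylbenzenesulfonamide
Product: 18 (2S)-5,7-bis(methoxymethoxy)-2-[4-methoxy-3-(3-methylbut-2-en-1-yl)phenyl]-8-methyl-6-(3-methylbut-2-en-1-yl)chroman-4-one, via 4-sulfonamido-2H-chromene 17 (not isolated)
Conditions: 16 (2.5 equiv), 3,3'-bis(2,4,6-triisopropylphenyl)-1,1'-binaphthalene-2,2'-diyl N-(trifluoromethanesulfonyl)phosphoramide (10 mol %, enantiomer selected for the (2S) product), 4 Å MS, toluene/CH2Cl2, −60 to −30 °C; then 1 M aq HCl, THF, 0 °C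
Reagents that add atoms: water, O
Why: Proposed new method: the chiral acid protonates the pivalate carbonyl of 15 and pivalic acid leaves, giving the O-aryl oxocarbenium ion O1=C2 (stabilised by the 4'-methoxy group of ring B) as a contact ion pair with the chiral phosphoramidate; the nucleophilic β-carbon of ynamide 16 adds to C2 (C2–C3 bond), the resulting keteniminium carbon is captured by C4a of ring A in a Friedel–Crafts step (C4–C4a bond), the proton lost on rearomatisation returns the acid, and enamide 17 is hydrolysed to the ketone in the acidic work-up. The closest known reaction types are the oxa-Povarov reaction (formal inverse-electron-demand [4+2] cycloaddition of O-aryl oxocarbenium ions with alkenes), keteniminium Friedel–Crafts cyclisations of ynamides and chiral-anion-directed additions to oxocarbenium ion pairs; an alkyne-level two-carbon partner under asymmetric control is the new element. Ring C closes by 6-exo-dig attack of the arene on the sp carbon of the keteniminium, the C3=C4 bond ending up inside the ring; if the ynamide is protonated first, the same two bonds form in reverse order (Friedel–Crafts, then 6-endo-trig attack of the enamide on the oxocarbenium) and converge on 17. The only new stereocentre, C2, is set when C3 adds to one face of the oxocarbenium held in the chiral pocket of the counter-anion, and should be (S). Regioselectivity is secured because C4a is the only unsubstituted carbon of ring A and because the carboxylate is a far better leaving group than the aryloxide, so the ion pair forms only in the wanted direction. Chemoselectivity over the two prenyl alkenes and the MOM acetals rests on the much higher nucleophilicity of the ynamide and on the low temperature.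

Step 10
Reactants: 18 (2S)-5,7-bis(methoxymethoxy)-2-[4-methoxy-3-(3-methylbut-2-en-1-yl)phenyl]-8-methyl-6-(3-methylbut-2-en-1-yl)chroman-4-one
Product: 19 (2S)-5,7-dihydroxy-2-[4-methoxy-3-(3-methylbut-2-en-1-yl)phenyl]-8-methyl-6-(3-methylbut-2-en-1-yl)chroman-4-one
Conditions: 3 M aq HCl, MeOH, 40 °C, short reaction time
Reagents that add atoms: none
Why: Acid-catalysed acetal exchange with methanol removes both MOM groups; the mild temperature is meant to spare the prenyl groups, and C2 can only be lost through ring-opening that needs base or forcing acid.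

Compound list
1 | 2,4,6-trihydroxybenzaldehyde | O=Cc1c(O)cc(O)cc1O | starting material
2 | 2-hydroxy-4,6-bis(methoxymethoxy)benzaldehyde | COCOc1cc(O)c(C=O)c(OCOC)c1 | intermediate
3 | ethyl 2-formyl-3,5-bis(methoxymethoxy)phenyl carbonate | CCOC(=O)Oc1cc(OCOC)cc(OCOC)c1C=O | intermediate
4 | 3,5-bis(methoxymethoxy)-2-methylphenol | COCOc1cc(O)c(C)c(OCOC)c1 | intermediate
5 | [3,5-bis(methoxymethoxy)-2-methylphenoxy]triisopropylsilane | COCOc1cc(O[Si](C(C)C)(C(C)C)C(C)C)c(C)c(OCOC)c1 | intermediate
6 | [2,6-bis(methoxymethoxy)-3-methyl-4-(triisopropylsilyloxy)phenyl]lithium | [Li]c1c(OCOC)cc(O[Si](C(C)C)(C(C)C)C(C)C)c(C)c1OCOC | intermediate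
7 | [3,5-bis(methoxymethoxy)-2-methyl-4-(3-methylbut-2-en-1-yl)phenoxy]triisopropylsilane | CC(C)=CCc1c(OCOC)cc(O[Si](C(C)C)(C(C)C)C(C)C)c(C)c1OCOC | intermediate
8 | 3,5-bis(methoxymethoxy)-2-methyl-4-(3-methylbut-2-en-1-yl)phenol | CC(C)=CCc1c(OCOC)cc(O)c(C)c1OCOC | intermediate
9 | 3-bromo-4-methoxybenzaldehyde | COc1ccc(C=O)cc1Br | starting material
10 | 2-bromo-4-(dimethoxymethyl)-1-methoxybenzene | COc1ccc(C(OC)OC)cc1Br | intermediate
11 | [5-(dimethoxymethyl)-2-methoxyphenyl]lithium | [Li]c1cc(C(OC)OC)ccc1OC | intermediate
12 | 4-(dimethoxymethyl)-1-methoxy-2-(3-methylbut-2-en-1-yl)benzene | COc1ccc(C(OC)OC)cc1CC=C(C)C | intermediate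
13 | 4-methoxy-3-(3-methylbut-2-en-1-yl)benzaldehyde | COc1ccc(C=O)cc1CC=C(C)C | intermediate
14 | chloro[4-methoxy-3-(3-methylbut-2-en-1-yl)phenyl]methyl pivalate (racemic) | COc1ccc(C(Cl)OC(=O)C(C)(C)C)cc1CC=C(C)C | intermediate
15 | [3,5-bis(methoxymethoxy)-2-methyl-4-(3-methylbut-2-en-1-yl)phenoxy][4-methoxy-3-(3-methylbut-2-en-1-yl)phenyl]methyl pivalate (racemic) | COc1ccc(C(Oc2cc(OCOC)c(CC=C(C)C)c(OCOC)c2C)OC(=O)C(C)(C)C)cc1CC=C(C)C | intermediate
16 | N-ethynyl-N,4-dimethylbenzenesulfonamide (terminal ynamide sold as a coupling reagent) | C#CN(C)S(=O)(=O)c1ccc(C)cc1 | starting material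
17 | N-[(2S)-5,7-bis(methoxymethoxy)-2-[4-methoxy-3-(3-methylbut-2-en-1-yl)phenyl]-8-methyl-6-(3-methylbut-2-en-1-yl)-2H-chromen-4-yl]-N,4-dimethylbenzenesulfonamide | COc1ccc([C@@H]2C=C(N(C)S(=O)(=O)c3ccc(C)cc3)c3c(OCOC)c(CC=C(C)C)c(OCOC)c(C)c3O2)cc1CC=C(C)C | intermediate
18 | (2S)-5,7-bis(methoxymethoxy)-2-[4-methoxy-3-(3-methylbut-2-en-1-yl)phenyl]-8-methyl-6-(3-methylbut-2-en-1-yl)chroman-4-one | COc1ccc([C@@H]2CC(=O)c3c(OCOC)c(CC=C(C)C)c(OCOC)c(C)c3O2)cc1CC=C(C)C | intermediate
19 | (2S)-5,7-dihydroxy-2-[4-methoxy-3-(3-methylbut-2-en-1-yl)phenyl]-8-methyl-6-(3-methylbut-2-en-1-yl)chroman-4-one | COc1ccc([C@@H]2CC(=O)c3c(O)c(CC=C(C)C)c(O)c(C)c3O2)cc1CC=C(C)C | target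

Total step count: 10. Longest linear sequence: 8 steps (steps 1–5, 8, 9, 10).

Steps most likely to fail

Step 9 (Proposed new method). The ion pair may give poor facial selectivity at C2. The ynamide may be consumed by addition of the released pivalic acid or of the catalyst. The oxocarbenium ion may alkylate ring A of a second molecule instead of being captured by the ynamide. The aryl ether oxygen may attack the keteniminium and divert the material into an alkyne–oxocarbenium metathesis. The fallback uses known chemistry, sets out from phenol 8 and aldehyde 13, and returns to the route at 18. Bromination of the single free ring position of 8 (NBS, CH2Cl2, −78 °C) should give the bromophenol F1. Double lithiation (n-BuLi, 2.2 equiv, THF, −78 °C) and acylation with N-methoxy-N-methylacetamide should give the 2-hydroxyacetophenone F2. Claisen–Schmidt condensation with 13 (KOH, EtOH, rt) should give the chalcone F3, whose only free ortho hydroxyl is the one that becomes O1. Oxa-Michael ring closure (NaOAc, EtOH, reflux) should give the racemic flavanone F4. Kinetic resolution by asymmetric transfer hydrogenation (RuCl(p-cymene)[(R,R)-TsDPEN], HCO2H/Et3N, rt) is expected to reduce the (2R) enantiomer to the cis-flavan-4-ol F5, by analogy with the (R)-carbinols this catalyst gives from aryl ketones, and to leave (2S)-18, which is separated and carried into step 10.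

Step 8. Addition of pivaloyl chloride to the electron-rich aldehyde may be incomplete or reversible, so that free acyl chloride acylates the phenoxide. The ionised chloro ester may alkylate the ring carbon of the phenol instead of its oxygen. Traces of HCl may add to the prenyl alkenes. The fallback sets out from 13 and 8 and returns to the route at 18. Pinnick oxidation of 13 (NaClO2, NaH2PO4, excess 2-methylbut-2-ene, t-BuOH/H2O) should give the benzoic acid F6. Esterification with 8 (EDC·HCl, DMAP, CH2Cl2) should give the aryl ester F7, forming O1–C2 by simple acylation. Reductive acetylation (i-Bu2AlH, CH2Cl2, −78 °C; then Ac2O, pyridine, DMAP, −78 °C) should give the α-acetoxy ether F8, which takes the place of 15 in step 9 and delivers 18.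

Step 10. The protic acid may cyclise the C6 prenyl group onto the freed 5- or 7-hydroxyl to a dimethylchroman, may hydrate the alkenes, or may erode the configuration at C2 through reversible ring-opening. The fallback sets out from 18 and returns at 19, and replaces protic solvolysis by silyl transfer under buffered conditions. Me3SiOTf and 2,2'-bipyridyl (CH2Cl2, 0 °C) should convert both aryl MOM ethers into the bis(trimethylsilyl) ether F9, the methoxymethyl groups being taken up by the bipyridyl. Stirring with water at rt should then hydrolyse the silyl ethers to 19.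

Further compounds
F1 | step 9 | 2-bromo-3,5-bis(methoxymethoxy)-6-methyl-4-(3-methylbut-2-en-1-yl)phenol | Oc1c(Br)c(OCOC)c(CC=C(C)C)c(OCOC)c1C
F2 | step 9 | 1-[2-hydroxy-4,6-bis(methoxymethoxy)-3-methyl-5-(3-methylbut-2-en-1-yl)phenyl]ethan-1-one | CC(=O)c1c(O)c(C)c(OCOC)c(CC=C(C)C)c1OCOC
F3 | step 9 | (E)-1-[2-hydroxy-4,6-bis(methoxymethoxy)-3-methyl-5-(3-methylbut-2-en-1-yl)phenyl]-3-[4-methoxy-3-(3-methylbut-2-en-1-yl)phenyl]prop-2-en-1-one | COc1ccc(/C=C/C(=O)c2c(O)c(C)c(OCOC)c(CC=C(C)C)c2OCOC)cc1CC=C(C)C
F4 | step 9 | racemic 5,7-bis(methoxymethoxy)-2-[4-methoxy-3-(3-methylbut-2-en-1-yl)phenyl]-8-methyl-6-(3-methylbut-2-en-1-yl)chroman-4-one | COc1ccc(C2CC(=O)c3c(OCOC)c(CC=C(C)C)c(OCOC)c(C)c3O2)cc1CC=C(C)C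
F5 | step 9 | (2R,4R)-5,7-bis(methoxymethoxy)-2-[4-methoxy-3-(3-methylbut-2-en-1-yl)phenyl]-8-methyl-6-(3-methylbut-2-en-1-yl)chroman-4-ol | COc1ccc([C@H]2C[C@@H](O)c3c(OCOC)c(CC=C(C)C)c(OCOC)c(C)c3O2)cc1CC=C(C)C
F6 | step 8 | 4-methoxy-3-(3-methylbut-2-en-1-yl)benzoic acid | COc1ccc(C(=O)O)cc1CC=C(C)C
F7 | step 8 | 3,5-bis(methoxymethoxy)-2-methyl-4-(3-methylbut-2-en-1-yl)phenyl 4-methoxy-3-(3-methylbut-2-en-1-yl)benzoate | COc1ccc(C(=O)Oc2cc(OCOC)c(CC=C(C)C)c(OCOC)c2C)cc1CC=C(C)C
F8 | step 8 | [3,5-bis(methoxymethoxy)-2-methyl-4-(3-methylbut-2-en-1-yl)phenoxy][4-methoxy-3-(3-methylbut-2-en-1-yl)phenyl]methyl acetate (racemic) | COc1ccc(C(OC(C)=O)Oc2cc(OCOC)c(CC=C(C)C)c(OCOC)c2C)cc1CC=C(C)C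
F9 | step 10 | (2S)-2-[4-methoxy-3-(3-methylbut-2-en-1-yl)phenyl]-8-methyl-6-(3-methylbut-2-en-1-yl)-5,7-bis(trimethylsilyloxy)chroman-4-one | COc1ccc([C@@H]2CC(=O)c3c(O[Si](C)(C)C)c(CC=C(C)C)c(O[Si](C)(C)C)c(C)c3O2)cc1CC=C(C)C
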